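The C21 chain is disconnected at C13–C14 (numbered from the ester oxygen), an unbiased CH2–CH2 bond separated by twelve methylenes from the ester oxygen and the catechol ring. Because both carbons are primary, unbranched and remote from the benzoate carbonyl, the bond can be forged directly at the alkane oxidation level by a B-alkyl Suzuki–Miyaura alkyl–alkyl coupling. In one flask oct-1-ene is hydroborated at its terminal carbon and the borane is joined to the fully assembled 13-bromotridecyl 2,3-bis(benzyloxy)benzoate, which delivers the entire skeleton in one operation. The precursor is an ω-bromoalkyl ester plus a feedstock olefin; hydrogenolysis of both benzyl ethers then frees the catechol.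

Key step: step 2

Assumption: 2,3-bis(benzyloxy)benzoic acid and 13-bromotridecan-1-ol are taken as catalogue compounds, and 9-BBN (sold as the dimer or as a THF solution) is drawn as its monomer.

Step 1
Reactants: 1 2,3-bis(benzyloxy)benzoic acid; 2 13-bromotridecan-1-ol
Product: 3 13-bromotridecyl 2,3-bis(benzyloxy)benzoate
Conditions: DCC (1.1 equiv), DMAP (0.1 equiv), CH2Cl2, 0 °C → rt
Reagents that add atoms: none
Why: Steglich esterification, in which DCC turns the acid into an O-acylisourea that DMAP relays as an acylpyridinium ion to the primary alcohol under neutral conditions, so the primary C–Br bond and both benzyl ethers should stay untouched and no stereocentre is formed.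

Step 2
Reactants: 3 13-bromotridecyl 2,3-bis(benzyloxy)benzoate; 4 oct-1-ene; 5 9-borabicyclo[3.3.1]nonane (9-BBN)
Product: 7 henicosyl 2,3-bis(benzyloxy)benzoate, via B-octyl-9-BBN 6 (not isolated)
Conditions: 4 (1.3 equiv), 5 (1.2 equiv, 0.5 M in THF), 0 °C → rt; then 3, Pd(OAc)2 (4 mol%), PCy3 (8 mol%), K3PO4·H2O (1.2 equiv), THF, rt
Reagents that add atoms: none
Why: 9-BBN adds to oct-1-ene in the anti-Markovnikov sense, so boron sits on the terminal carbon that becomes C14 of the chain, and hydroxide from K3PO4·H2O converts borane 6 into the borate that can transmetalate. The electron-rich Pd(0)–PCy3 complex inserts into the primary C13–Br bond of 3 by an SN2-type oxidative addition, the octyl group is transferred from boron, and reductive elimination forms the C13–C14 bond, while the bulky phosphine keeps β-hydride elimination of the alkylpalladium species slower than these events. The closest known reaction type is the room-temperature B-alkyl Suzuki–Miyaura alkyl–alkyl cross-coupling of unactivated primary alkyl bromides with Pd/trialkylphosphine catalysts. No ring is closed and no stereocentre is created. The step needs chemoselectivity for C–Br over the ester carbonyl and the benzylic C–O bonds; this is secured by the mild base, the non-nucleophilic borane and the twelve methylenes between the reacting carbon and the ester oxygen, and 9-BBN is kept below the amount of olefin so that no B–H remains to reduce the ester. Only the primary octyl group should leave boron, because the two secondary bridgehead B–C bonds of the bicycle transmetalate far more slowly.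

Step 3
Reactants: 7 henicosyl 2,3-bis(benzyloxy)benzoate
Product: 8 Gentiside I (henicosyl 2,3-dihydroxybenzoate)
Conditions: H2 (1 atm), 10% Pd/C, THF–EtOH 1:1, rt
Reagents that add atoms: none
Why: Catalytic hydrogenolysis should cleave only the two benzylic C–O bonds of the aryl benzyl ethers, because the primary alkyl ester, the saturated chain and the arene are inert at 1 atm and room temperature, and no stereocentre is involved.

Compound list
1 | 2,3-bis(benzyloxy)benzoic acid | OC(=O)c1cccc(OCc2ccccc2)c1OCc1ccccc1 | starting material
2 | 13-bromotridecan-1-ol | OCCCCCCCCCCCCCBr | starting material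
3 | 13-bromotridecyl 2,3-bis(benzyloxy)benzoate | BrCCCCCCCCCCCCCOC(=O)c1cccc(OCc2ccccc2)c1OCc1ccccc1 | intermediate
4 | oct-1-ene | C=CCCCCCC | starting material
5 | 9-borabicyclo[3.3.1]nonane (9-BBN, monomer drawn) | B1C2CCCC1CCC2 | starting material
6 | B-octyl-9-BBN (9-octyl-9-borabicyclo[3.3.1]nonane) | CCCCCCCCB1C2CCCC1CCC2 | intermediate
7 | henicosyl 2,3-bis(benzyloxy)benzoate | CCCCCCCCCCCCCCCCCCCCCOC(=O)c1cccc(OCc2ccccc2)c1OCc1ccccc1 | intermediate
8 | Gentiside I (henicosyl 2,3-dihydroxybenzoate) | CCCCCCCCCCCCCCCCCCCCCOC(=O)c1cccc(O)c1O | target

Total step count: 3. Longest linear sequence: 3 (1 → 3 → 7 → 8).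

Steps most likely to fail

Step 2. β-Hydride elimination and hydrodebromination of the alkylpalladium intermediate may outrun a slow, heterogeneous transmetalation. The fallback replaces cross-coupling by olefination. It sets out from 3, which is heated with PPh3 in MeCN and should give [13-{[2,3-bis(benzyloxy)benzoyl]oxy}tridecyl]triphenylphosphonium bromide F1. Deprotonation with NaHMDS in THF at −78 °C and Wittig reaction with commercial octanal should give (Z)-henicos-13-en-1-yl 2,3-bis(benzyloxy)benzoate F2, in which the C13–C14 link is present as a double bond. The conditions of step 3 (H2, Pd/C) should saturate the alkene and cleave both benzyl ethers at once, so the fallback returns to the route at 8.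

Step 3. Hydrogenolysis may stall through poisoning of the catalyst by phosphine or boron residues carried over from step 2, or through the low solubility of the waxy substrate. The free catechol may also oxidise in air during work-up. The fallback is a non-reductive Lewis-acid debenzylation. It sets out from 7, which is treated with BCl3 and pentamethylbenzene as cation scavenger in CH2Cl2 at −78 °C, and it returns directly at 8 without any new compound.

Step 1. The O-acylisourea of the ortho-substituted acid may rearrange by O→N acyl shift faster than it is intercepted, and DMAP may be slowly quaternised by the primary bromide. The fallback activates the alcohol instead of the acid. It sets out from 1 and 2 under Mitsunobu conditions (PPh3, DIAD, THF, 0 °C → rt), where the carboxylate displaces the alkoxyphosphonium group at C1 of the chain, and it returns at 3 without any new compound.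

Further compounds
F1 | step 2 | [13-{[2,3-bis(benzyloxy)benzoyl]oxy}tridecyl]triphenylphosphonium bromide | [Br-].O=C(OCCCCCCCCCCCCC[P+](c1ccccc1)(c1ccccc1)c1ccccc1)c1cccc(OCc2ccccc2)c1OCc1ccccc1
F2 | step 2 | (Z)-henicos-13-en-1-yl 2,3-bis(benzyloxy)benzoate | CCCCCCC/C=C\CCCCCCCCCCCCOC(=O)c1cccc(OCc2ccccc2)c1OCc1ccccc1
F0 | step 3 | none | none
F0 | step 1 | none | none
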